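**Retrosynthetic overview**
1. Target 20 is two (2S)-flavans joined C8–CH2–C8. The last disconnections are the two O-benzyl groups and the carbinol oxygen of 18, which comes from 8-lithioflavan 17 (unmethylated unit, from alpinetin 12) and flavan-8-carbaldehyde 11 (C-methylated unit).
2. Key disconnection: the pyran ring of the C-methylated unit is cut at C4–C4a and O1–C8a, giving aryl iodide 7 and (S)-3-iodo-1-phenylpropan-1-ol 9. Both bonds should form in one palladium/norbornene ortho-alkylation/ipso-etherification.
3. Enabling feature: C4a and C8a are adjacent carbons of that benzene ring, and C8a's other neighbour C8 carries the bridge carbon (masked as a dioxolane). An iodide at C8a therefore has one free ortho C–H (C4a) and one blocked ortho site, and O1 sits on the stereocentre C2, which can be bought as an alcohol.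
4. Iodide 7 comes from 2,6-dimethoxytoluene 1 by sterically controlled C–H borylation/iodination, formylation, chelation-controlled demethylation, benzylation and acetalisation.
5. Ring order: both benzene rings are bought; the pyran ring of the C-methylated unit forms in step 7; the pyran ring of the other unit is present in alpinetin.

Key step: step 7

Remark: alpinetin 12 is taken as the commercial natural (2S)-flavanone, and carbinol 18 is carried as a mixture of both configurations at the new carbinol carbon, which becomes CH2 in step 14.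

**Route**

Step 1
Reactants: 1 2,6-dimethoxytoluene
Product: 3 5-iodo-1,3-dimethoxy-2-methylbenzene, via pinacol arylboronate 2 (not isolated)
Conditions: [Ir(OMe)(cod)]2 (1 mol %), dtbpy (2 mol %), B2pin2 (1.0 equiv), THF, 80 °C; evaporate; then CuI (10 mol %), 1,10-phenanthroline (20 mol %), KI (1.5 equiv), MeOH/H2O, air, 80 °C
Reagents that add atoms: potassium iodide, [K+].[I-]
Why: Iridium-catalysed C–H borylation is sterically controlled and should take the only ring C–H of 1 without an ortho substituent (para to the methyl group), and copper-catalysed aerobic iodination of the aryl pinacol boronate then puts iodine on the same carbon (one-pot C–H borylation/halogenation).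

Step 2
Reactants: 3 5-iodo-1,3-dimethoxy-2-methylbenzene
Product: 4 6-iodo-2,4-dimethoxy-3-methylbenzaldehyde
Conditions: Cl2CHOMe (1.5 equiv), TiCl4 (2 equiv), CH2Cl2, −10 to 0 °C; then ice/H2O
Reagents that add atoms: dichloromethyl methyl ether, COC(Cl)Cl; water, O
Why: Rieche formylation (electrophilic aromatic substitution): the two free ring positions of 3 are equivalent by symmetry and each is ortho to one and para to the other methoxy group, so one aldehyde should result and the formyl group deactivates the ring against a second substitution.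

Step 3
Reactants: 4 6-iodo-2,4-dimethoxy-3-methylbenzaldehyde
Product: 5 2-hydroxy-6-iodo-4-methoxy-3-methylbenzaldehyde
Conditions: BCl3 (1.2 equiv), CH2Cl2, −78 to 0 °C; then H2O
Reagents that add atoms: none
Why: Chelation-controlled ortho-demethylation: BCl3 binds the aldehyde oxygen and should cleave only the methyl ether ortho to it through a six-membered chelate, leaving the para methoxy group.

Step 4
Reactants: 5 2-hydroxy-6-iodo-4-methoxy-3-methylbenzaldehyde
Product: 6 2-(benzyloxy)-6-iodo-4-methoxy-3-methylbenzaldehyde
Conditions: BnBr (1.2 equiv), K2CO3 (1.5 equiv), DMF, 60 °C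
Reagents that add atoms: benzyl bromide, BrCc1ccccc1
Why: Williamson etherification of the hydrogen-bonded salicylaldehyde phenol, for which a polar solvent and mild heating are the usual remedy.

Step 5
Reactants: 6 2-(benzyloxy)-6-iodo-4-methoxy-3-methylbenzaldehyde
Product: 7 2-[2-(benzyloxy)-6-iodo-4-methoxy-3-methylphenyl]-1,3-dioxolane
Conditions: ethylene glycol (5 equiv), p-TsOH (5 mol %), toluene, reflux, Dean–Stark
Reagents that add atoms: ethylene glycol, OCCO
Why: Acid-catalysed acetalisation with azeotropic removal of water masks the aldehyde, which could otherwise intercept the norbornyl–palladium intermediate of step 7, as a base-stable 1,3-dioxolane.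

Step 6
Reactants: 8 (S)-3-chloro-1-phenylpropan-1-ol
Product: 9 (S)-3-iodo-1-phenylpropan-1-ol
Conditions: NaI (3 equiv), acetone, reflux
Reagents that add atoms: sodium iodide, [Na+].[I-]
Why: Finkelstein halide exchange (SN2 at the primary carbon, driven by precipitation of NaCl) should give the primary iodide needed in step 7 without touching the stereocentre.

Step 7
Reactants: 7 2-[2-(benzyloxy)-6-iodo-4-methoxy-3-methylphenyl]-1,3-dioxolane; 9 (S)-3-iodo-1-phenylpropan-1-ol (1.5 equiv)
Product: 10 (2S)-7-(benzyloxy)-8-(1,3-dioxolan-2-yl)-5-methoxy-6-methyl-2-phenylchromane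
Conditions: Pd(OAc)2 (10 mol %), t-BuXPhos (20 mol %), norbornene (2 equiv), Cs2CO3 (3 equiv), 1,4-dioxane, 100 °C, argon
Reagents that add atoms: none
Why: Proposed new method: a palladium/norbornene (Catellani-type) annulation in which zerovalent palladium inserts into the C8a–I bond of 7, norbornene insertion and palladation of the only free ortho C–H (C4a) give an aryl–norbornyl palladacycle of divalent palladium, the primary iodide of 9 alkylates C4a through a tetravalent palladium intermediate (new C4–C4a bond), norbornene is extruded, and the resulting arylpalladium alkoxide forms the O1–C8a bond by reductive elimination. The closest known reaction types are the Catellani ortho-alkylation with ipso C–N ring closure by bromoalkylamines (indolines, tetrahydroquinolines), the palladium/norbornene annulation of aryl iodides with epoxides to 2,3-dihydrobenzofurans, and the palladium-catalysed intramolecular etherification of aryl halides with secondary alcohols, which gives 2-substituted chromans without loss of enantiopurity; new is their merger to a six-membered O-heterocycle from a 1,3-iodo alcohol. The pyran ring closes by C(aryl)–O reductive elimination from a seven-membered oxapalladacycle, formally a 6-exo ipso substitution at C8a. No stereocentre is created: C2 comes from 9 and keeps its configuration because the C2–O bond is never broken, so (S)-9 should give the (S)-flavan. The step needs site selectivity (C8 carries the dioxolane, so C4a–H is the only ortho C–H and norbornene must leave after one alkylation), alkylation before etherification (norbornene insertion into the arylpalladium iodide is faster than alkoxide exchange with the weak carbonate base), and reductive elimination faster than β-hydride elimination of the benzylic palladium alkoxide (bulky di-tert-butylbiaryl phosphine).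

Step 8
Reactants: 10 (2S)-7-(benzyloxy)-8-(1,3-dioxolan-2-yl)-5-methoxy-6-methyl-2-phenylchromane
Product: 11 (2S)-7-(benzyloxy)-5-methoxy-6-methyl-2-phenylchromane-8-carbaldehyde
Conditions: 1 M HCl, THF, rt
Reagents that add atoms: water, O
Why: Acid-catalysed hydrolysis of an electron-rich aryl dioxolane is fast under conditions too mild to ionise the flavan C2–O1 bond.

Step 9
Reactants: 12 alpinetin, (2S)-7-hydroxy-5-methoxy-2-phenylchroman-4-one
Product: 13 (2S)-7-(benzyloxy)-5-methoxy-2-phenylchroman-4-one
Conditions: BnOH (1.2 equiv), PPh3 (1.3 equiv), DIAD (1.3 equiv), THF, 0 °C to rt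
Reagents that add atoms: benzyl alcohol, OCc1ccccc1
Why: Mitsunobu etherification of the acidic 7-OH under neutral conditions avoids the base-induced ring opening to the chalcone that would racemise C2.

Step 10
Reactants: 13 (2S)-7-(benzyloxy)-5-methoxy-2-phenylchroman-4-one
Product: 14 (2S,4S)-7-(benzyloxy)-5-methoxy-2-phenylchroman-4-ol (2,4-cis)
Conditions: NaBH4 (2 equiv), THF/MeOH, 0 °C to rt
Reagents that add atoms: none
Why: Hydride reduction of the flavanone carbonyl by axial delivery should give the equatorial 2,4-cis alcohol; the C4 configuration is of no consequence because C4 becomes CH2 in step 11.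

Step 11
Reactants: 14 (2S,4S)-7-(benzyloxy)-5-methoxy-2-phenylchroman-4-ol
Product: 15 (2S)-7-(benzyloxy)-5-methoxy-2-phenylchromane
Conditions: Et3SiH (3 equiv), TFA (5 equiv), CH2Cl2, 0 °C
Reagents that add atoms: none
Why: Ionic hydrogenation: TFA ionises the benzylic alcohol to a cation stabilised by the ortho methoxy and para benzyloxy groups, and Et3SiH delivers hydride.

Step 12
Reactants: 15 (2S)-7-(benzyloxy)-5-methoxy-2-phenylchromane
Product: 16 (2S)-7-(benzyloxy)-8-bromo-5-methoxy-2-phenylchromane
Conditions: NBS (1.0 equiv), CH2Cl2, −78 to 0 °C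
Reagents that add atoms: N-bromosuccinimide, O=C1CCC(=O)N1Br
Why: Electrophilic aromatic bromination of a 5,7-dialkoxyflavan should go to C8, next to the tied-back ring oxygen, rather than to C6, which is flanked by two alkoxy groups; this is the selectivity known for O-benzylated catechins.

Step 13
Reactants: 16 (2S)-7-(benzyloxy)-8-bromo-5-methoxy-2-phenylchromane (1.2 equiv); 11 (2S)-7-(benzyloxy)-5-methoxy-6-methyl-2-phenylchromane-8-carbaldehyde
Product: 18 [(2S)-7-(benzyloxy)-5-methoxy-2-phenylchroman-8-yl][(2S)-7-(benzyloxy)-5-methoxy-6-methyl-2-phenylchroman-8-yl]methanol as a mixture of carbinol epimers, via aryllithium 17 (not isolated)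
Conditions: n-BuLi (1.2 equiv), THF, −78 °C; then 11, −78 to −20 °C; then H2O
Reagents that add atoms: none
Why: Bromine–lithium exchange at −78 °C gives the 8-lithioflavan, which should add to the aldehyde (1,2-addition); the new carbinol centre forms without control and is removed in step 14.

Step 14
Reactants: 18 bis(flavan-8-yl)methanol (epimer mixture)
Product: 19 (2S)-7-(benzyloxy)-8-{[(2S)-7-(benzyloxy)-5-methoxy-2-phenylchroman-8-yl]methyl}-5-methoxy-6-methyl-2-phenylchromane
Conditions: Et3SiH (5 equiv), TFA (5 equiv), CH2Cl2, −20 to 0 °C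
Reagents that add atoms: none
Why: Ionic hydrogenation of the doubly benzylic carbinol through its diarylmethyl cation, which is stabilised by four ortho and two para oxygen substituents.

Step 15
Reactants: 19 bis-O-benzyl methylene-bridged biflavan
Product: 20 (2S)-8-{[(2S)-7-hydroxy-5-methoxy-2-phenylchroman-8-yl]methyl}-5-methoxy-6-methyl-2-phenylchroman-7-ol (target)
Conditions: H2 (1 atm), Pd(OH)2/C, EtOAc/MeOH, rt
Reagents that add atoms: none
Why: Catalytic hydrogenolysis should cleave the two aryl benzyl ethers; the cyclic benzylic C2–O1 bonds of flavans react much more slowly, and the reaction is stopped after uptake of two equivalents of hydrogen.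

**Compound list**
1 | 2,6-dimethoxytoluene | COc1cccc(OC)c1C | starting material
2 | 2-(3,5-dimethoxy-4-methylphenyl)-4,4,5,5-tetramethyl-1,3,2-dioxaborolane | COc1cc(B2OC(C)(C)C(C)(C)O2)cc(OC)c1C | intermediate
3 | 5-iodo-1,3-dimethoxy-2-methylbenzene | COc1cc(I)cc(OC)c1C | intermediate
4 | 6-iodo-2,4-dimethoxy-3-methylbenzaldehyde | COc1cc(I)c(C=O)c(OC)c1C | intermediate
5 | 2-hydroxy-6-iodo-4-methoxy-3-methylbenzaldehyde | COc1cc(I)c(C=O)c(O)c1C | intermediate
6 | 2-(benzyloxy)-6-iodo-4-methoxy-3-methylbenzaldehyde | COc1cc(I)c(C=O)c(OCc2ccccc2)c1C | intermediate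
7 | 2-[2-(benzyloxy)-6-iodo-4-methoxy-3-methylphenyl]-1,3-dioxolane | COc1cc(I)c(C2OCCO2)c(OCc2ccccc2)c1C | intermediate
8 | (S)-3-chloro-1-phenylpropan-1-ol | O[C@@H](CCCl)c1ccccc1 | starting material
9 | (S)-3-iodo-1-phenylpropan-1-ol | O[C@@H](CCI)c1ccccc1 | intermediate
10 | (2S)-7-(benzyloxy)-8-(1,3-dioxolan-2-yl)-5-methoxy-6-methyl-2-phenylchromane | COc1c(C)c(OCc2ccccc2)c(C2OCCO2)c2c1CC[C@@H](c1ccccc1)O2 | intermediate
11 | (2S)-7-(benzyloxy)-5-methoxy-6-methyl-2-phenylchromane-8-carbaldehyde | COc1c(C)c(OCc2ccccc2)c(C=O)c2c1CC[C@@H](c1ccccc1)O2 | intermediate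
12 | alpinetin, (2S)-7-hydroxy-5-methoxy-2-phenylchroman-4-one | COc1cc(O)cc2c1C(=O)C[C@@H](c1ccccc1)O2 | starting material
13 | (2S)-7-(benzyloxy)-5-methoxy-2-phenylchroman-4-one | COc1cc(OCc3ccccc3)cc2c1C(=O)C[C@@H](c1ccccc1)O2 | intermediate
14 | (2S,4S)-7-(benzyloxy)-5-methoxy-2-phenylchroman-4-ol | COc1cc(OCc3ccccc3)cc2c1[C@@H](O)C[C@@H](c1ccccc1)O2 | intermediate
15 | (2S)-7-(benzyloxy)-5-methoxy-2-phenylchromane | COc1cc(OCc3ccccc3)cc2c1CC[C@@H](c1ccccc1)O2 | intermediate
16 | (2S)-7-(benzyloxy)-8-bromo-5-methoxy-2-phenylchromane | COc1cc(OCc3ccccc3)c(Br)c2c1CC[C@@H](c1ccccc1)O2 | intermediate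
17 | [(2S)-7-(benzyloxy)-5-methoxy-2-phenylchroman-8-yl]lithium | COc1cc(OCc3ccccc3)c([Li])c2c1CC[C@@H](c1ccccc1)O2 | intermediate
18 | [(2S)-7-(benzyloxy)-5-methoxy-2-phenylchroman-8-yl][(2S)-7-(benzyloxy)-5-methoxy-6-methyl-2-phenylchroman-8-yl]methanol (both carbinol epimers) | COc1cc(OCc2ccccc2)c(C(O)c2c(OCc3ccccc3)c(C)c(OC)c3c2O[C@H](c2ccccc2)CC3)c2c1CC[C@@H](c1ccccc1)O2 | intermediate
19 | (2S)-7-(benzyloxy)-8-{[(2S)-7-(benzyloxy)-5-methoxy-2-phenylchroman-8-yl]methyl}-5-methoxy-6-methyl-2-phenylchromane | COc1cc(OCc2ccccc2)c(Cc2c(OCc3ccccc3)c(C)c(OC)c3c2O[C@H](c2ccccc2)CC3)c2c1CC[C@@H](c1ccccc1)O2 | intermediate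
20 | (2S)-8-{[(2S)-7-hydroxy-5-methoxy-2-phenylchroman-8-yl]methyl}-5-methoxy-6-methyl-2-phenylchroman-7-ol | COc1cc(O)c(Cc2c(O)c(C)c(OC)c3c2O[C@H](c2ccccc2)CC3)c2c1CC[C@@H](c1ccccc1)O2 | target

**Step count**
Total: 15 steps. Longest linear sequence: 10 steps (1, 2, 3, 4, 5, 7, 8, 13, 14, 15).

**Steps most likely to fail**

Step 7 (proposed new method). C–H palladation at C4a may be slowed by the flanking C5 methoxy group, β-hydride elimination of the benzylic palladium alkoxide may outrun C–O reductive elimination (the iodide is then lost as C–H and the carbinol is oxidised), or base-induced closure of 9 to an oxetane may use up the alkylating agent. The fallback uses known chemistry only, sets out from 7 and comes back at 10; O1 then comes from a phenol and C2 is set by catalyst control and inverted. Palladium-catalysed hydroxylation of the aryl iodide (Pd2(dba)3, t-BuXPhos, KOH, dioxane/H2O, 100 °C) should give 3-(benzyloxy)-2-(1,3-dioxolan-2-yl)-5-methoxy-4-methylphenol F1. Magnesium-mediated ortho-formylation (MgCl2, Et3N, paraformaldehyde, MeCN, reflux) at the only free ring position should give 4-(benzyloxy)-3-(1,3-dioxolan-2-yl)-2-hydroxy-6-methoxy-5-methylbenzaldehyde F2. Claisen–Schmidt condensation with acetophenone (KOH, EtOH) should give (E)-3-[4-(benzyloxy)-3-(1,3-dioxolan-2-yl)-2-hydroxy-6-methoxy-5-methylphenyl]-1-phenylprop-2-en-1-one F3. Asymmetric transfer hydrogenation of both C=C and C=O (RuCl[(R,R)-TsDPEN](p-cymene), HCO2Na, MeOH/H2O) should give 3-(benzyloxy)-2-(1,3-dioxolan-2-yl)-6-[(3R)-3-hydroxy-3-phenylpropyl]-5-methoxy-4-methylphenol F4. Intramolecular Mitsunobu etherification (PPh3, DIAD, THF) with inversion at the carbinol carbon should then close the pyran ring to 10.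

Step 13. The 1,2-addition between two di-ortho-substituted, electron-rich partners may be slow, so that the aryllithium is protonated or attacks its own ortho benzyl ether (Wittig-type shift) instead. The fallback replaces carbonyl addition by a cross-coupling, sets out from 11 and 17 and comes back at 19, so step 14 is not needed. NaBH4 reduction of 11 should give [(2S)-7-(benzyloxy)-5-methoxy-6-methyl-2-phenylchroman-8-yl]methanol F5, and MsCl/Et3N followed by LiCl should give (2S)-7-(benzyloxy)-8-(chloromethyl)-5-methoxy-6-methyl-2-phenylchromane F6, which has no free ring position for self-alkylation. Transmetalation of 17 with ZnCl2 should give chloro[(2S)-7-(benzyloxy)-5-methoxy-2-phenylchroman-8-yl]zinc F7, and Negishi coupling of F6 with F7 (Pd(OAc)2, SPhos, THF, 50 °C) should give 19.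

Step 12. The bromination may show poor site selectivity between C8 and C6, which would put the bridge on the wrong carbon. The fallback drops halogenation, sets out from 15 and 11 and comes back at 19. It is a reductive Friedel–Crafts benzylation (TFA, CH2Cl2, 0 °C, then Et3SiH): the protonated aldehyde of 11 alkylates 15 to carbinol 18 in the flask, and the derived cation is reduced. This electrophile is far bulkier than a bromonium source, and the hydroxyalkylation is reversible until hydride capture, so the less congested C8 site should be favoured more strongly. No new compound is made, and steps 13 and 14 are not needed.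

**Further compounds**
F1 | step 7 | 3-(benzyloxy)-2-(1,3-dioxolan-2-yl)-5-methoxy-4-methylphenol | COc1cc(O)c(C2OCCO2)c(OCc2ccccc2)c1C
F2 | step 7 | 4-(benzyloxy)-3-(1,3-dioxolan-2-yl)-2-hydroxy-6-methoxy-5-methylbenzaldehyde | COc1c(C=O)c(O)c(C2OCCO2)c(OCc2ccccc2)c1C
F3 | step 7 | (E)-3-[4-(benzyloxy)-3-(1,3-dioxolan-2-yl)-2-hydroxy-6-methoxy-5-methylphenyl]-1-phenylprop-2-en-1-one | COc1c(/C=C/C(=O)c2ccccc2)c(O)c(C2OCCO2)c(OCc2ccccc2)c1C
F4 | step 7 | 3-(benzyloxy)-2-(1,3-dioxolan-2-yl)-6-[(3R)-3-hydroxy-3-phenylpropyl]-5-methoxy-4-methylphenol | COc1c(CC[C@@H](O)c2ccccc2)c(O)c(C2OCCO2)c(OCc2ccccc2)c1C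
F5 | step 13 | [(2S)-7-(benzyloxy)-5-methoxy-6-methyl-2-phenylchroman-8-yl]methanol | COc1c(C)c(OCc2ccccc2)c(CO)c2c1CC[C@@H](c1ccccc1)O2
F6 | step 13 | (2S)-7-(benzyloxy)-8-(chloromethyl)-5-methoxy-6-methyl-2-phenylchromane | COc1c(C)c(OCc2ccccc2)c(CCl)c2c1CC[C@@H](c1ccccc1)O2
F7 | step 13 | chloro[(2S)-7-(benzyloxy)-5-methoxy-2-phenylchroman-8-yl]zinc | COc1cc(OCc3ccccc3)c([Zn]Cl)c2c1CC[C@@H](c1ccccc1)O2
F0 | step 12 | none | none
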